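**Strategy**

The target is the 1(10),4(5)-diepoxide of eupatolide 8-O-tiglate, so both oxiranes are added last to the (E,E)-cyclodecadiene. The route rests on cutting the methylene lactone ring (O–C6–C7–C11–C12) at O–C6 and C11–C7: before epoxidation C6 is allylic to C4=C5, so this ring is the 1,2-adduct of an acyclic (E,E)-C4=C5–C6=C7 diene and 2-bromoacrylic acid. One palladium-catalysed [3+2] heteroannulation makes both bonds, both stereocentres and the exocyclic methylene. The diene carries on C7 a glyceraldehyde-derived dioxolane as a temporary stereocontrol element; it is then cleaved to the C8 aldehyde, which closes the ten-membered ring by chromium-mediated allylation.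

Key step: step 7

Remark: germacrane numbering is used for the carbon atoms (C6 bears the lactone oxygen, C7 bears C11, C8 the tiglate, C10 and C4 the methyl groups). The 8R carbinol is assumed to be the main product of the ring closure in step 11.

**Route**

Step 1
Reactants: 1 4-pentyn-1-ol
Product: 2 4-pentynal
Conditions: TEMPO (10 mol %), PhI(OAc)2 (1.1 equiv), CH2Cl2, rt; used crude
Reagents that add atoms: none
Why: Oxoammonium (TEMPO/PhI(OAc)2) oxidation of the primary alcohol stops at the aldehyde and does not touch the terminal alkyne.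

Step 2
Reactants: 2 4-pentynal; 3 ethyl 2-(triphenyl-λ5-phosphanylidene)propanoate
Product: 4 ethyl (2E)-2-methylhept-2-en-6-ynoate
Conditions: CH2Cl2, rt
Reagents that add atoms: none
Why: Wittig olefination with a stabilised α-branched ylide should give the E-trisubstituted enoate, which becomes the C1=C10 alkene with its methyl group.

Step 3
Reactants: 4 ethyl (2E)-2-methylhept-2-en-6-ynoate
Product: 5 (2E)-2-methylhept-2-en-6-yn-1-ol
Conditions: i-Bu2AlH (2.2 equiv), CH2Cl2, −78 °C; aq. potassium sodium tartrate
Reagents that add atoms: none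
Why: i-Bu2AlH reduces the conjugated ester by 1,2-hydride delivery to the allylic alcohol without changing the alkene geometry.

Step 4
Reactants: 5 (2E)-2-methylhept-2-en-6-yn-1-ol
Product: 6 tert-butyl(dimethyl){[(2E)-2-methylhept-2-en-6-yn-1-yl]oxy}silane
Conditions: TBSCl, imidazole, DMF, rt
Reagents that add atoms: tert-butyl(chloro)dimethylsilane CC(C)(C)[Si](C)(C)Cl
Why: Silylation masks the primary allylic alcohol (the future C9–O) for the organoaluminium and palladium steps.

Step 5
Reactants: 7 (4R)-2,2-dimethyl-1,3-dioxolane-4-carbaldehyde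
Product: 8 (4S)-4-[(E)-2-iodoethenyl]-2,2-dimethyl-1,3-dioxolane
Conditions: CrCl2 (6 equiv), CHI3 (2 equiv), THF, 0 °C
Reagents that add atoms: iodoform IC(I)I
Why: Takai olefination converts the aldehyde into the E-vinyl iodide under non-basic conditions, so the α-oxygenated stereocentre should not epimerise.

Step 6
Reactants: 6 tert-butyl(dimethyl){[(2E)-2-methylhept-2-en-6-yn-1-yl]oxy}silane; 8 (4S)-4-[(E)-2-iodoethenyl]-2,2-dimethyl-1,3-dioxolane
Product: 10 (4S)-4-[(1E,3E,7E)-9-{[tert-butyl(dimethyl)silyl]oxy}-4,8-dimethylnona-1,3,7-trien-1-yl]-2,2-dimethyl-1,3-dioxolane, via alkenyldimethylalane 9 (not isolated)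
Conditions: Me3Al (2 equiv), Cp2ZrCl2 (0.25 equiv), CH2Cl2, 0 °C to rt; volatiles removed; then 8, ZnCl2 (1 equiv), Pd(PPh3)4 (5 mol %), THF, rt
Reagents that add atoms: trimethylaluminium C[Al](C)C
Why: Zirconium-catalysed syn-carboalumination of the terminal alkyne fixes the E-trisubstituted C4=C5 bond (methyl and aluminium cis), and Negishi coupling with the E-iodide proceeds with retention at both partners to give the (E,E)-diene.

Step 7
Reactants: 10 (4S)-4-[(1E,3E,7E)-9-{[tert-butyl(dimethyl)silyl]oxy}-4,8-dimethylnona-1,3,7-trien-1-yl]-2,2-dimethyl-1,3-dioxolane; 11 2-bromoprop-2-enoic acid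
Product: 12 (4S,5R)-5-[(1E,5E)-7-{[tert-butyl(dimethyl)silyl]oxy}-2,6-dimethylhepta-1,5-dien-1-yl]-4-[(4S)-2,2-dimethyl-1,3-dioxolan-4-yl]-3-methylideneoxolan-2-one
Conditions: 11 (1.5 equiv), Pd(OAc)2 (10 mol %), PPh3 (20 mol %), Ag2CO3 (1.5 equiv), DMF, 70 °C
Reagents that add atoms: none
Why: Zerovalent palladium inserts into the C–Br bond of 11 (present as its carboxylate), the alkenylpalladium adds syn across the less substituted C6=C7 terminus of the diene (C11 to C7, palladium to C6), and the carboxylate-ligated η3-allyl complex over C6–C5–C4 collapses by C–O bond formation at C6, so O–C6 and C11–C7 form in one catalytic cycle. The closest known reaction type is the Larock heteroannulation of 1,3-dienes by vinylic halides that carry a carboxylic acid. The lactone ring closes by 5-exo attack of the palladium-bound carboxylate oxygen on the allyl terminus C6, the seven-membered alternative at C4 being disfavoured. C7 is controlled by the dioxolane stereocentre: in the rotamer with the allylic C–H eclipsing the alkene (minimal 1,3-allylic strain) the palladium reagent should add anti to the allylic C–O bond, as osmylation and nitrile oxide cycloaddition of such alkenyl dioxolanes do; C6 then follows from syn addition across the E-alkene with inner-sphere C–O formation, which places C5 and C8 trans on the lactone. The step needs regioselectivity for C7 over the fully substituted terminus C4 and over the isolated trisubstituted alkene, which sterics and the stability of the η3-allyl intermediate should secure, and retention of the E-C4=C5 geometry, which holds because the allyl unit keeps its syn arrangement.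

Step 8
Reactants: 12 (4S,5R)-5-[(1E,5E)-7-{[tert-butyl(dimethyl)silyl]oxy}-2,6-dimethylhepta-1,5-dien-1-yl]-4-[(4S)-2,2-dimethyl-1,3-dioxolan-4-yl]-3-methylideneoxolan-2-one
Product: 13 (4S,5R)-4-[(4S)-2,2-dimethyl-1,3-dioxolan-4-yl]-5-[(1E,5E)-7-hydroxy-2,6-dimethylhepta-1,5-dien-1-yl]-3-methylideneoxolan-2-one
Conditions: HF·pyridine, pyridine/THF, 0 °C to rt
Reagents that add atoms: none
Why: Buffered fluoride cleaves the primary allylic silyl ether while the acetonide, the allylic lactone and the methylene Michael acceptor should survive.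

Step 9
Reactants: 13 (4S,5R)-4-[(4S)-2,2-dimethyl-1,3-dioxolan-4-yl]-5-[(1E,5E)-7-hydroxy-2,6-dimethylhepta-1,5-dien-1-yl]-3-methylideneoxolan-2-one
Product: 14 (4S,5R)-5-[(1E,5E)-7-bromo-2,6-dimethylhepta-1,5-dien-1-yl]-4-[(4S)-2,2-dimethyl-1,3-dioxolan-4-yl]-3-methylideneoxolan-2-one
Conditions: NBS, Me2S, CH2Cl2, −20 °C to 0 °C
Reagents that add atoms: N-bromosuccinimide O=C1CCC(=O)N1Br
Why: Corey–Kim bromination displaces an alkoxysulfonium ion by bromide at the primary allylic carbon under neutral conditions, without allylic transposition and without a phosphine that could add to the methylene lactone.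

Step 10
Reactants: 14 (4S,5R)-5-[(1E,5E)-7-bromo-2,6-dimethylhepta-1,5-dien-1-yl]-4-[(4S)-2,2-dimethyl-1,3-dioxolan-4-yl]-3-methylideneoxolan-2-one
Product: 16 (2R,3S)-2-[(1E,5E)-7-bromo-2,6-dimethylhepta-1,5-dien-1-yl]-4-methylidene-5-oxooxolane-3-carbaldehyde, via vicinal diol 15 (not isolated)
Conditions: H5IO6 (2 equiv), EtOAc, rt
Reagents that add atoms: none
Why: Periodic acid hydrolyses the terminal acetonide and cleaves the resulting 1,2-diol in the same flask (glycol cleavage), which removes the stereocontrol element and leaves C8 as the aldehyde under acidic conditions that should neither epimerise C7 nor trigger β-elimination of the lactone carboxylate.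

Step 11
Reactants: 16 (2R,3S)-2-[(1E,5E)-7-bromo-2,6-dimethylhepta-1,5-dien-1-yl]-4-methylidene-5-oxooxolane-3-carbaldehyde
Product: 17 eupatolide, (3aR,4R,6E,10E,11aR)-4-hydroxy-6,10-dimethyl-3-methylidene-3a,4,5,8,9,11a-hexahydrocyclodeca[b]furan-2(3H)-one
Conditions: CrCl2 (8 equiv), THF, rt, 16 added by syringe pump over 12 h to 2 mM
Reagents that add atoms: none
Why: Nozaki–Hiyama allylation: CrCl2 turns the allylic bromide into an allylchromium species that equilibrates by 1,3-metal shift, and because bonding through C1 would need an eight-membered ring containing the E-C4=C5 alkene, the ring should close only through C9 via the C1-bound isomer in a six-membered chair transition state, giving the E-C1=C10 alkene (tether equatorial) and, with the aldehyde oxygen anti to the β-acyloxy C6–O bond, the 8R carbinol.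

Step 12
Reactants: 17 eupatolide; 18 (2E)-2-methylbut-2-enoyl chloride (tigloyl chloride)
Product: 19 eupatolide 8-O-tiglate, (3aR,4R,6E,10E,11aR)-6,10-dimethyl-3-methylidene-2-oxo-2,3,3a,4,5,8,9,11a-octahydrocyclodeca[b]furan-4-yl (2E)-2-methylbut-2-enoate
Conditions: 18 (1.5 equiv), Et3N (3 equiv), DMAP (0.2 equiv), CH2Cl2, 0 °C
Reagents that add atoms: none
Why: DMAP-catalysed acylation of the secondary C8 alcohol by the acid chloride proceeds with retention at C8 and keeps the E geometry of the tigloyl group.

Step 13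
Reactants: 19 eupatolide 8-O-tiglate
Product: 20 (1R,4R,5R,6S,7R,8R,10R)-1,10:4,5-diepoxy-8-{[(2E)-2-methylbut-2-enoyl]oxy}germacr-11(13)-en-12,6-olide (target)
Conditions: mCPBA (2.5 equiv), NaHCO3 (5 equiv), CH2Cl2, 0 °C to rt
Reagents that add atoms: 3-chloroperoxybenzoic acid OOC(=O)c1cccc(Cl)c1
Why: Prilezhaev epoxidation should attack only the two electron-rich trisubstituted ring alkenes (not the two conjugated ones), each on its exposed outer face in the crown conformer with both methyl groups on the β face, which gives the 1β,10α (1R,10R) and 4α,5β (4R,5R) oxiranes as in peracid epoxidations of costunolide-type germacranolides.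

**Compound list**

1 | 4-pentyn-1-ol | C#CCCCO | starting material
2 | 4-pentynal | C#CCCC=O | intermediate
3 | ethyl 2-(triphenyl-λ5-phosphanylidene)propanoate | CCOC(=O)C(C)=P(c1ccccc1)(c1ccccc1)c1ccccc1 | starting material
4 | ethyl (2E)-2-methylhept-2-en-6-ynoate | C#CCC/C=C(\C)C(=O)OCC | intermediate
5 | (2E)-2-methylhept-2-en-6-yn-1-ol | C#CCC/C=C(\C)CO | intermediate
6 | tert-butyl(dimethyl){[(2E)-2-methylhept-2-en-6-yn-1-yl]oxy}silane | C#CCC/C=C(\C)CO[Si](C)(C)C(C)(C)C | intermediate
7 | (4R)-2,2-dimethyl-1,3-dioxolane-4-carbaldehyde ((R)-glyceraldehyde acetonide) | CC1(C)OC[C@@H](O1)C=O | starting material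
8 | (4S)-4-[(E)-2-iodoethenyl]-2,2-dimethyl-1,3-dioxolane | CC1(C)OC[C@@H](O1)/C=C/I | intermediate
9 | [(1E,5E)-7-{[tert-butyl(dimethyl)silyl]oxy}-2,6-dimethylhepta-1,5-dien-1-yl](dimethyl)alumane | C[Al](C)/C=C(\C)CC/C=C(\C)CO[Si](C)(C)C(C)(C)C | intermediate
10 | (4S)-4-[(1E,3E,7E)-9-{[tert-butyl(dimethyl)silyl]oxy}-4,8-dimethylnona-1,3,7-trien-1-yl]-2,2-dimethyl-1,3-dioxolane | CC1(C)OC[C@@H](O1)/C=C/C=C(\C)CC/C=C(\C)CO[Si](C)(C)C(C)(C)C | intermediate
11 | 2-bromoprop-2-enoic acid (2-bromoacrylic acid) | C=C(Br)C(=O)O | starting material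
12 | (4S,5R)-5-[(1E,5E)-7-{[tert-butyl(dimethyl)silyl]oxy}-2,6-dimethylhepta-1,5-dien-1-yl]-4-[(4S)-2,2-dimethyl-1,3-dioxolan-4-yl]-3-methylideneoxolan-2-one | C=C1C(=O)O[C@H](/C=C(\C)CC/C=C(\C)CO[Si](C)(C)C(C)(C)C)[C@H]1[C@H]2COC(C)(C)O2 | intermediate
13 | (4S,5R)-4-[(4S)-2,2-dimethyl-1,3-dioxolan-4-yl]-5-[(1E,5E)-7-hydroxy-2,6-dimethylhepta-1,5-dien-1-yl]-3-methylideneoxolan-2-one | C=C1C(=O)O[C@H](/C=C(\C)CC/C=C(\C)CO)[C@H]1[C@H]2COC(C)(C)O2 | intermediate
14 | (4S,5R)-5-[(1E,5E)-7-bromo-2,6-dimethylhepta-1,5-dien-1-yl]-4-[(4S)-2,2-dimethyl-1,3-dioxolan-4-yl]-3-methylideneoxolan-2-one | C=C1C(=O)O[C@H](/C=C(\C)CC/C=C(\C)CBr)[C@H]1[C@H]2COC(C)(C)O2 | intermediate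
15 | (4R,5R)-5-[(1E,5E)-7-bromo-2,6-dimethylhepta-1,5-dien-1-yl]-4-[(1S)-1,2-dihydroxyethyl]-3-methylideneoxolan-2-one | C=C1C(=O)O[C@H](/C=C(\C)CC/C=C(\C)CBr)[C@H]1[C@H](O)CO | intermediate
16 | (2R,3S)-2-[(1E,5E)-7-bromo-2,6-dimethylhepta-1,5-dien-1-yl]-4-methylidene-5-oxooxolane-3-carbaldehyde | C=C1C(=O)O[C@H](/C=C(\C)CC/C=C(\C)CBr)[C@H]1C=O | intermediate
17 | eupatolide, (3aR,4R,6E,10E,11aR)-4-hydroxy-6,10-dimethyl-3-methylidene-3a,4,5,8,9,11a-hexahydrocyclodeca[b]furan-2(3H)-one | C1/C(C)=C/[C@H]2OC(=O)C(=C)[C@@H]2[C@H](O)C/C(C)=C/C1 | intermediate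
18 | (2E)-2-methylbut-2-enoyl chloride (tigloyl chloride) | C/C=C(\C)C(Cl)=O | starting material
19 | eupatolide 8-O-tiglate, (3aR,4R,6E,10E,11aR)-6,10-dimethyl-3-methylidene-2-oxo-2,3,3a,4,5,8,9,11a-octahydrocyclodeca[b]furan-4-yl (2E)-2-methylbut-2-enoate | C1/C(C)=C/[C@H]2OC(=O)C(=C)[C@@H]2[C@H](OC(=O)/C(C)=C/C)C/C(C)=C/C1 | intermediate
20 | (1R,4R,5R,6S,7R,8R,10R)-1,10:4,5-diepoxy-8-{[(2E)-2-methylbut-2-enoyl]oxy}germacr-11(13)-en-12,6-olide | C=C1C(=O)O[C@H]2[C@H]1[C@H](OC(=O)/C(C)=C/C)C[C@@]1(C)O[C@@H]1CC[C@@]1(C)O[C@H]21 | target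

**Step count and risks**

Total step count: 13. Longest linear sequence: 12 steps (from 1 through steps 1–4 and 6–13 to 20); step 5 is a one-step branch.

The three steps most likely to fail:

First, step 7 (key step). Migratory insertion at the 1,2-disubstituted, α-branched diene terminus may be slow, so that 11 is consumed by reduction or oligomerisation. The allylpalladium intermediate may lose a β-hydride to give a triene before the C–O bond forms. The dioxolane may discriminate poorly between the two alkene faces. The fallback sets out from 10 and keeps the same two-bond disconnection but makes the bonds by a radical–polar crossover. Malonic acid and Mn(OAc)3 (KOAc, AcOH, 45 °C) generate a malonyl radical that adds to C7; the allyl radical is oxidised to the cation and trapped at C6 by the carboxyl group, which should give the trans α-carboxy lactone F1. Decarboxylative Mannich methylenation (aqueous CH2O, Et2NH, NaOAc, AcOH, 60 °C) then leads back to the route at 12.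

Second, step 11. Closure through C9 must outrun intermolecular coupling and protonation of the allylchromium species, which slow addition at high dilution is meant to secure. The face of the aldehyde is chosen by the folding of the chain, so addition from the other face would give the C8 epimer. The fallback sets out from 16 and covers this stereochemical failure. If the cyclisation gives mainly 8-epi-eupatolide F2, this alcohol is not acylated with retention but esterified with inversion under Mitsunobu conditions (tiglic acid, PPh3, DIAD, toluene, 0 °C to rt). This installs the tiglate with the required 8R configuration and rejoins the route at 19, so step 12 is not needed.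

Third, step 13. The first-formed mono-epoxide may undergo acid-promoted transannular cyclisation onto the remaining ring alkene, and face selectivity at one of the two alkenes may be incomplete when both are oxidised together. The fallback sets out from 17 and installs the oxiranes one at a time without acid. Hydroxyl-directed epoxidation of the homoallylic C1=C10 bond (VO(acac)2, t-BuOOH, CH2Cl2, 0 °C) should give 1β,10α-epoxyeupatolide F3. Acylation with 18 under the conditions of step 12 gives its 8-O-tiglate F4. Neutral epoxidation of the remaining C4=C5 bond with dimethyldioxirane (acetone, 0 °C) comes back to the route at 20.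

**Further compounds**

F1 | step 7 | (4S,5R)-5-[(1E,5E)-7-{[tert-butyl(dimethyl)silyl]oxy}-2,6-dimethylhepta-1,5-dien-1-yl]-4-[(4S)-2,2-dimethyl-1,3-dioxolan-4-yl]-2-oxooxolane-3-carboxylic acid (mixture at C3) | OC(=O)C1C(=O)O[C@H](/C=C(\C)CC/C=C(\C)CO[Si](C)(C)C(C)(C)C)[C@H]1[C@H]2COC(C)(C)O2
F2 | step 11 | 8-epi-eupatolide, (3aR,4S,6E,10E,11aR)-4-hydroxy-6,10-dimethyl-3-methylidene-3a,4,5,8,9,11a-hexahydrocyclodeca[b]furan-2(3H)-one | C1/C(C)=C/[C@H]2OC(=O)C(=C)[C@@H]2[C@@H](O)C/C(C)=C/C1
F3 | step 13 | 1β,10α-epoxyeupatolide, (1R,6R,7R,8R,10R)-1,10-epoxy-8-hydroxygermacra-4,11(13)-dien-12,6-olide | C1/C(C)=C/[C@H]2OC(=O)C(=C)[C@@H]2[C@H](O)C[C@@]2(C)O[C@@H]2C1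
F4 | step 13 | 1β,10α-epoxyeupatolide 8-O-tiglate, (1R,6R,7R,8R,10R)-1,10-epoxy-8-{[(2E)-2-methylbut-2-enoyl]oxy}germacra-4,11(13)-dien-12,6-olide | C1/C(C)=C/[C@H]2OC(=O)C(=C)[C@@H]2[C@H](OC(=O)/C(C)=C/C)C[C@@]2(C)O[C@@H]2C1
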